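Numbering: ring A is the cyclohexene C5–C6–C7–C8–C9–C10 (C5=C10, C14H3 on C10, acyloxy on C6). Ring B is the cis-fused lactone O–C8–C7–C11(=C13H2)–C12(=O). The chain C4(C15H3)–C3–C2–C1(OH) sits on C5.
Enabling feature: C5 is one end of the tetrasubstituted ring-A alkene C5=C10 and also carries the C4 methine with its C15 methyl. One oxidation level up, C10=C5–C4=C15 is a 1,3-diene, which is what an enyne metathesis between a C5≡C4 alkyne and a C10(=CH2)CH3 methallyl group produces.
Retrosynthetic cuts, in order: the C6–O acyl bond and C11=C13; H2 off C4–C15; C5=C10 together with C4=C15 (enyne metathesis, opens ring A); C8–C9 and O8–C12 (methallylboration and lactonisation, opens ring B); C6–C7 (cross-aldol); C5–C6 (alkyne formylation).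
Forward: the C1–C6 ynal is joined to the C7/C8/C11/C12 aldehyde ester, the methallyl unit C9/C10/C14/C15 is added and ring B closes. Ring A then closes by metathesis, and C4, the ester and C13 follow.
Stereochemistry: C6 and C7 come from an (S)-diarylprolinol-catalysed anti aldol and C8 from a pinene-derived methallylborane. C4 is relayed from the C6 hydroxyl by directed hydrogenation, and the acyl stereocentre comes from (R)-2-methylbutanoic acid.

Key step: step 6

Assumption: the (S)-diarylprolinol is taken to induce in the same sense as (S)-proline, and the borane from (−)-α-pinene to follow the accepted cyclic transition-state model; both reagents are available in either enantiomeric form.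

Step 1
Reactants: 1 pent-4-yn-1-ol
Product: 2 tert-butyl(pent-4-yn-1-yloxy)diphenylsilane
Conditions: TBDPSCl, imidazole, CH2Cl2, 0 °C to rt
Reagents that add atoms: tert-butyl(chloro)diphenylsilane, CC(C)(C)[Si](Cl)(c1ccccc1)c1ccccc1
Why: Routine silylation of a primary alcohol (silyl ether protection); the TBDPS group is chosen because it withstands n-BuLi, LDA, both metal-catalysed steps and the later selective removal of the C6 triethylsilyl ether.

Step 2
Reactants: 2 tert-butyl(pent-4-yn-1-yloxy)diphenylsilane
Product: 3 6-[(tert-butyldiphenylsilyl)oxy]hex-2-ynal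
Conditions: n-BuLi, THF, −78 °C; DMF, −78 °C to 0 °C; inverse quench into cold 1 M HCl
Reagents that add atoms: N,N-dimethylformamide, CN(C)C=O
Why: Formylation of a lithium acetylide with DMF is the standard route to alk-2-ynals, and the acidic inverse quench protonates the liberated dimethylamine before it can add to the ynal.

Step 3
Reactants: 3 6-[(tert-butyldiphenylsilyl)oxy]hex-2-ynal; 4 methyl 4-oxobutanoate
Product: 5 anti aldol adduct methyl (3S,4R)-9-[(tert-butyldiphenylsilyl)oxy]-3-formyl-4-hydroxynon-5-ynoate
Conditions: (S)-bis[3,5-bis(trifluoromethyl)phenyl](pyrrolidin-2-yl)methanol (10 mol %), H2O (3 equiv), 1,4-dioxane, rt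
Reagents that add atoms: none
Why: Enamine-catalysed direct cross-aldol reaction, a pairing (enolisable aldehyde donor, non-enolisable ynal acceptor, diarylprolinol catalyst) that is known to be anti-selective: the E-enamine of 4 attacks the ynal held by a hydrogen bond to the catalyst hydroxyl, in the same sense as with (S)-proline, which sets C7 (S) and C6 (R), and the neutral medium leaves the γ-hydroxy ester open.

Step 4
Reactants: 5 anti aldol adduct
Product: 6 methyl (3S,4R)-9-[(tert-butyldiphenylsilyl)oxy]-3-formyl-4-[(triethylsilyl)oxy]non-5-ynoate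
Conditions: TESOTf, 2,6-lutidine, CH2Cl2, −78 °C
Reagents that add atoms: triethylsilyl trifluoromethanesulfonate, CC[Si](CC)(CC)OS(=O)(=O)C(F)(F)F
Why: Silylation with a silyl triflate and a hindered pyridine base at low temperature is the usual way to cap β-hydroxy aldehydes without retro-aldol, elimination or epimerisation at C7, and it blocks O6 so that only O8 can later close the lactone.

Step 5
Reactants: 6 C6-silylated aldehyde ester; 7 2-methylallylmagnesium chloride
Product: 11 enyne lactone (4R,5R)-5-(2-methylallyl)-4-[(1R)-6-(TBDPS-oxy)-1-(TES-oxy)hex-2-yn-1-yl]oxolan-2-one, via methallylborane 8 (not isolated), via borinate 9 (not isolated), via hydroxy ester 10 (not isolated)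
Conditions: (+)-Ipc2BOMe, 7, Et2O, 0 °C to rt; 6, −78 °C; 30% H2O2, pH 7 buffer, MeOH, 0 °C to rt; PPTS (cat.), CH2Cl2, rt
Reagents that add atoms: none
Why: Brown-type asymmetric methallylboration through a chair Zimmerman–Traxler transition state: the isopinocampheyl groups derived from (−)-α-pinene select the aldehyde face that gives (8R), reagent control being known to dominate the small intrinsic bias of α-branched aldehydes towards allylboranes, and the liberated C8 hydroxyl closes ring B on the C12 methyl ester (cis-lactone, because C7 and C8 are anti) while O6 stays blocked as its silyl ether.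

Step 6
Reactants: 11 enyne lactone
Product: 12 diene lactone (ring A closed; C5=C10 ring alkene and C4=C15 methylene)
Conditions: second-generation Hoveyda–Grubbs catalyst RuCl2(SIMes)(=CH-C6H4-2-OiPr) (10 mol %), ethylene (1 atm), toluene (0.005 M), 80 °C
Reagents that add atoms: none
Why: The precatalyst and ethylene give the propagating Ru=CH2, which adds across C5≡C4 through a ruthenacyclobutene with its CH2 on the less hindered C4 and ruthenium on C5 (next to the branched, silyloxy-bearing C6), and ring opening gives the C5 vinylcarbene that already carries C4=C15. This carbene takes up the tethered C10=CH2 through a ruthenacyclobutane, and cycloreversion forms C5=C10 and returns Ru=CH2, so that the methallyl CH2 is handed on to C4 of the next molecule. The closest known reaction type is ruthenium-catalysed ring-closing enyne metathesis of 1,7-enynes to 1-(alk-1-en-2-yl)cyclohexenes, here at the demanding end of its scope because a 1,1-disubstituted alkene has to end up in a tetrasubstituted ring alkene. Ring A closes in the exo mode to a six-membered ring with only C5 of the alkyne inside it, whereas the endo alternative would need ruthenium on C4 and a seven-membered ring. No stereocentre is formed, and C6, C7 and C8 are not touched. The step needs regioselective carbene addition, ring closure faster than capture of the C5 carbene by ethylene or a second alkyne, and the absence of a competing alkene; these are secured by the steric difference between C6 and C3, by the cis-lactone that holds the C6 and C9 arms on one face of ring B, by high dilution at 80 °C and by the still saturated lactone.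

Step 7
Reactants: 12 diene lactone
Product: 14 α-(diethoxyphosphoryl) diene lactone (phosphonate on C11), via enol phosphate 13 (not isolated)
Conditions: LDA (1.1 equiv), THF, −78 °C; ClP(O)(OEt)2, −78 °C to rt; LDA (2.2 equiv), −78 °C to rt; AcOH
Reagents that add atoms: diethyl chlorophosphate, CCOP(=O)(Cl)OCC
Why: O-Phosphorylation of the lactone enolate and base-induced 1,3-migration of phosphorus from oxygen to carbon (vinyl phosphate to α-phosphono lactone rearrangement) is an established entry to Horner–Wadsworth–Emmons reagents for α-methylenation; it is placed here because O6 is still silylated, so the only strong-base step of the endgame meets no free hydroxyl and no epimerisable ester, and the new C11 centre is of no consequence since it becomes sp2 again.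

Step 8
Reactants: 14 α-phosphono diene lactone
Product: 15 C6 alcohol of 14
Conditions: HF·pyridine, pyridine, THF, 0 °C
Reagents that add atoms: none
Why: Selective desilylation: buffered HF cleaves the secondary triethylsilyl ether far faster than the primary TBDPS ether, and the cold, nearly neutral medium gives the C6 hydroxyl no opportunity to migrate onto C12 (translactonisation).

Step 9
Reactants: 15 C6 alcohol
Product: 16 (4S)-dihydro alcohol (C4–C15H3 set, C5=C10 retained)
Conditions: H2 (1 atm), [Ir(cod)(PCy3)(py)]PF6 (5 mol %), CH2Cl2, 0 °C to rt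
Reagents that add atoms: none
Why: Hydroxyl-directed homogeneous hydrogenation of a homoallylic 1,1-disubstituted alkene: A1,3 strain with C14H3 and C6 twists the C4=C15 unit out of the plane of C5=C10 with C15H2 on the hydroxyl-bearing face and the C3 chain on the opposite face, so iridium bound to O6 delivers H2 to the alkene face that looks towards C6 and sets C4 as S, while the tetrasubstituted C5=C10 reacts far more slowly.

Step 10
Reactants: 16 (4S)-dihydro alcohol; 17 (R)-2-methylbutanoic acid
Product: 18 C6 (R)-2-methylbutanoate of 16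
Conditions: DCC, DMAP, CH2Cl2, 0 °C to rt
Reagents that add atoms: none
Why: Steglich esterification is the standard mild acylation for hindered secondary alcohols; the acyl stereocentre comes unchanged from 17, and the weakly basic medium neither enolises the activated acid to a significant extent nor triggers migration of the lactone to O6.

Step 11
Reactants: 18 phosphono lactone ester
Product: 19 α-methylene lactone ester, C1 TBDPS ether of the target
Conditions: 37% aq. HCHO, K2CO3, THF, 0 °C
Reagents that add atoms: formaldehyde, C=O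
Why: Horner–Wadsworth–Emmons olefination of an α-phosphono lactone with formaldehyde under carbonate conditions is a well-used α-methylenation that deprotonates only the doubly activated C11–H, so the 2-methylbutanoate stereocentre, the C6 ester and the lactone are not touched.

Step 12
Reactants: 19 C1 TBDPS ether of the target
Product: 20 target CNP0291605.3
Conditions: HF·pyridine, THF, 0 °C to rt
Reagents that add atoms: none
Why: Fluoride-mediated cleavage of the TBDPS ether under acidic, weakly nucleophilic conditions leaves the α-methylene lactone, the ester and its α-stereocentre untouched, which basic fluoride sources might not.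

Compound list
1 | pent-4-yn-1-ol | C#CCCCO | starting material
2 | tert-butyl(pent-4-yn-1-yloxy)diphenylsilane | C#CCCCO[Si](c1ccccc1)(c1ccccc1)C(C)(C)C | intermediate
3 | 6-[(tert-butyldiphenylsilyl)oxy]hex-2-ynal | O=CC#CCCCO[Si](c1ccccc1)(c1ccccc1)C(C)(C)C | intermediate
4 | methyl 4-oxobutanoate | COC(=O)CCC=O | starting material
5 | methyl (3S,4R)-9-[(tert-butyldiphenylsilyl)oxy]-3-formyl-4-hydroxynon-5-ynoate (anti aldol; C7 S, C6 R) | O=C[C@@H](CC(=O)OC)[C@@H](O)C#CCCCO[Si](c1ccccc1)(c1ccccc1)C(C)(C)C | intermediate
6 | methyl (3S,4R)-9-[(tert-butyldiphenylsilyl)oxy]-3-formyl-4-[(triethylsilyl)oxy]non-5-ynoate | O=C[C@@H](CC(=O)OC)[C@@H](O[Si](CC)(CC)CC)C#CCCCO[Si](c1ccccc1)(c1ccccc1)C(C)(C)C | intermediate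
7 | 2-methylallylmagnesium chloride | C=C(C)C[Mg]Cl | starting material
8 | B-(2-methylallyl)diisopinocampheylborane, isopinocampheyl groups from (−)-α-pinene (not isolated) | C=C(C)CB([C@H]1C[C@H]2C[C@@H]([C@@H]1C)C2(C)C)[C@H]1C[C@H]2C[C@@H]([C@@H]1C)C2(C)C | intermediate
9 | O8-diisopinocampheylborinate of hydroxy ester 10 (not isolated) | C=C(C)C[C@@H](OB([C@H]1C[C@H]2C[C@@H]([C@@H]1C)C2(C)C)[C@H]1C[C@H]2C[C@@H]([C@@H]1C)C2(C)C)[C@@H](CC(=O)OC)[C@@H](O[Si](CC)(CC)CC)C#CCCCO[Si](c1ccccc1)(c1ccccc1)C(C)(C)C | intermediate
10 | methyl (3R,4R)-4-hydroxy-6-methyl-3-[(1R)-6-(TBDPS-oxy)-1-(TES-oxy)hex-2-yn-1-yl]hept-6-enoate (not isolated) | C=C(C)C[C@@H](O)[C@@H](CC(=O)OC)[C@@H](O[Si](CC)(CC)CC)C#CCCCO[Si](c1ccccc1)(c1ccccc1)C(C)(C)C | intermediate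
11 | (4R,5R)-5-(2-methylallyl)-4-[(1R)-6-(TBDPS-oxy)-1-(TES-oxy)hex-2-yn-1-yl]oxolan-2-one (cis-β,γ-disubstituted lactone, 1,7-enyne) | C=C(C)C[C@H]1OC(=O)C[C@H]1[C@@H](O[Si](CC)(CC)CC)C#CCCCO[Si](c1ccccc1)(c1ccccc1)C(C)(C)C | intermediate
12 | (3aR,4R,7aR)-6-methyl-5-[5-(TBDPS-oxy)pent-1-en-2-yl]-4-(TES-oxy)-3a,4,7,7a-tetrahydro-1-benzofuran-2(3H)-one (H6, H7, H8 all cis) | C1C(=O)O[C@@H]2CC(C)=C(C(=C)CCCO[Si](c3ccccc3)(c3ccccc3)C(C)(C)C)[C@H](O[Si](CC)(CC)CC)[C@H]12 | intermediate
13 | diethyl enol phosphate of 12 (C11=C12, phosphate on the C12 oxygen; not isolated) | C1=C(OP(=O)(OCC)OCC)O[C@@H]2CC(C)=C(C(=C)CCCO[Si](c3ccccc3)(c3ccccc3)C(C)(C)C)[C@H](O[Si](CC)(CC)CC)[C@H]12 | intermediate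
14 | 12 with a diethoxyphosphoryl group on C11 (either C11 epimer serves; C6, C7, C8 as in 12) | CCOP(=O)(OCC)C1C(=O)O[C@@H]2CC(C)=C(C(=C)CCCO[Si](c3ccccc3)(c3ccccc3)C(C)(C)C)[C@H](O[Si](CC)(CC)CC)[C@H]12 | intermediate
15 | C6 alcohol of 14 (hydroxyl cis to C11 and O8) | CCOP(=O)(OCC)C1C(=O)O[C@@H]2CC(C)=C(C(=C)CCCO[Si](c3ccccc3)(c3ccccc3)C(C)(C)C)[C@H](O)[C@H]12 | intermediate
16 | (4S)-dihydro derivative of 15, side chain (2S)-5-(TBDPS-oxy)pentan-2-yl on C5 | CCOP(=O)(OCC)C1C(=O)O[C@@H]2CC(C)=C([C@@H](C)CCCO[Si](c3ccccc3)(c3ccccc3)C(C)(C)C)[C@H](O)[C@H]12 | intermediate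
17 | (R)-2-methylbutanoic acid | CC[C@@H](C)C(=O)O | starting material
18 | C6 (R)-2-methylbutanoate of 16 | CCOP(=O)(OCC)C1C(=O)O[C@@H]2CC(C)=C([C@@H](C)CCCO[Si](c3ccccc3)(c3ccccc3)C(C)(C)C)[C@H](OC(=O)[C@H](C)CC)[C@H]12 | intermediate
19 | C1 TBDPS ether of the target (α-methylene lactone in place) | C=C1C(=O)O[C@@H]2CC(C)=C([C@@H](C)CCCO[Si](c3ccccc3)(c3ccccc3)C(C)(C)C)[C@H](OC(=O)[C@H](C)CC)[C@H]12 | intermediate
20 | (3aR,4R,7aR)-5-[(2S)-5-hydroxypentan-2-yl]-6-methyl-3-methylidene-2-oxo-2,3,3a,4,7,7a-hexahydro-1-benzofuran-4-yl (2R)-2-methylbutanoate | C=C1C(=O)O[C@@H]2CC(C)=C([C@@H](C)CCCO)[C@H](OC(=O)[C@H](C)CC)[C@H]12 | target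

Total step count: 12. Longest linear sequence: 12 steps, from 1 to 20.

The step most likely to fail is step 6. Closure of the C5 carbene onto the 1,1-disubstituted alkene may be so slow that capture by ethylene, alkyne oligomerisation or catalyst decay takes over. The fallback sets out from 11 and separates the two events. Cross enyne metathesis with ethylene (second-generation Grubbs catalyst RuCl2(SIMes)(PCy3)(=CHPh), ethylene, CH2Cl2, 40 °C) is run on purpose to give the 2,3-disubstituted buta-1,3-diene F1. This already holds C4=C15 and carries a C5=CH2 group. Diene–ene ring-closing metathesis follows with the molybdenum alkylidene Mo(=CHCMe2Ph)(=N-2,6-iPr2C6H3)[OCMe(CF3)2]2 in benzene at 60 °C under an argon sweep. Catalysts of this class are known to form tetrasubstituted ring alkenes. The closure forms C5=C10 and comes back to the route at 12.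

Second is step 9. Facial selectivity at C4 may be poor, C5=C10 may be over-reduced, or the phosphoryl oxygen may hold the iridium away from O6. The fallback sets out from 14 and replaces substrate direction by catalyst control. Hydrogenation of the silyl ether uses a chiral iridium phosphine–oxazoline complex, [Ir(cod)(tBu-PHOX)]B[3,5-(CF3)2C6H3]4, under H2 in CH2Cl2, with the ligand antipode chosen by experiment. It should give the (4S)-dihydro triethylsilyl ether F2, and buffered HF·pyridine then comes back to the route at 16.

Third is step 5. Facial selectivity may be poor, because open-chain induction from C7 and C6 (Felkin–Anh and 1,3-anti) points to the other aldehyde face, and the borane has to overrule whatever part of this bias survives in the cyclic transition state. The fallback sets out from 6 and uses that bias. Hosomi–Sakurai addition of trimethyl(2-methylallyl)silane with BF3·OEt2 in CH2Cl2 at −78 °C should give the C8-epimeric hydroxy ester F3, which closes with PPTS to the trans-lactone F4. Aminolysis with AlMe3 and dimethylamine hydrochloride opens it to the γ-hydroxy dimethylamide F5, and MsCl with Et3N at 0 °C gives the C8 mesylate F6. On warming, the amide oxygen displaces the mesylate with inversion at C8 to give the iminium lactone mesylate F7. Its hydrolysis in aqueous NaHCO3–THF comes back to the route at 11.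

Further compounds
F1 | step 6 | (4R,5R)-5-(2-methylallyl)-4-[(1R)-2,3-dimethylidene-6-(TBDPS-oxy)-1-(TES-oxy)hexyl]oxolan-2-one | C=C(C)C[C@H]1OC(=O)C[C@H]1[C@@H](O[Si](CC)(CC)CC)C(=C)C(=C)CCCO[Si](c1ccccc1)(c1ccccc1)C(C)(C)C
F2 | step 9 | (4S)-dihydro derivative of 14, C6 triethylsilyl ether retained | CCOP(=O)(OCC)C1C(=O)O[C@@H]2CC(C)=C([C@@H](C)CCCO[Si](c3ccccc3)(c3ccccc3)C(C)(C)C)[C@H](O[Si](CC)(CC)CC)[C@H]12
F3 | step 5 | C8 epimer of hydroxy ester 10 | C=C(C)C[C@H](O)[C@@H](CC(=O)OC)[C@@H](O[Si](CC)(CC)CC)C#CCCCO[Si](c1ccccc1)(c1ccccc1)C(C)(C)C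
F4 | step 5 | C8 epimer of 11 (trans-β,γ-disubstituted lactone) | C=C(C)C[C@@H]1OC(=O)C[C@H]1[C@@H](O[Si](CC)(CC)CC)C#CCCCO[Si](c1ccccc1)(c1ccccc1)C(C)(C)C
F5 | step 5 | γ-hydroxy N,N-dimethylamide from F4 | C=C(C)C[C@H](O)[C@@H](CC(=O)N(C)C)[C@@H](O[Si](CC)(CC)CC)C#CCCCO[Si](c1ccccc1)(c1ccccc1)C(C)(C)C
F6 | step 5 | C8 methanesulfonate of F5 | C=C(C)C[C@H](OS(C)(=O)=O)[C@@H](CC(=O)N(C)C)[C@@H](O[Si](CC)(CC)CC)C#CCCCO[Si](c1ccccc1)(c1ccccc1)C(C)(C)C
F7 | step 5 | 2-(dimethyliminio)oxolane methanesulfonate with the C8 configuration of 11 | C=C(C)C[C@H]1OC(=[N+](C)C)C[C@H]1[C@@H](O[Si](CC)(CC)CC)C#CCCCO[Si](c1ccccc1)(c1ccccc1)C(C)(C)C.CS(=O)(=O)[O-]
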